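**Retrosynthetic overview**
- The target is reached from a norbornene C20-boronate by C–B oxidation (retention) and exo-face hydrogenation of the C4=C5 bond.
- Ring B and the bicyclo[2.2.1]heptane form together in one intramolecular Diels–Alder reaction (C8–C19 and C6–C20 bonds) between a 1-alkyl-2-isopropylcyclopentadiene and an (E)-alkenylboronate held on ring A.
- The diene comes from a 2-alkylcyclopent-2-enone plus iPrMgCl (dehydration in the cycloaddition pot); the dienophile comes from a vinyl group by cross-metathesis.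
- Ring A (C11–C18 bond, equatorial Br) comes from a bromonium cyclization onto a silicon-tethered allylsilane; C16 is taken from (R)-linalool (1).
- The chain comes from 1 by allylic oxidation, CH2Bpin homologation and Suzuki coupling with a bromocyclopentenone. Ring order: A first, then B and the norbornane in one step.

Assumption: locants C1–C20 are those of the target SMILES atoms read left to right (C4 = CH–iPr, C8 = quaternary bridgehead, C11 = C–Me, C13 = CHBr, C16 = C(Me)OH, C18/C19 = ring-fusion CH, C20 = CHOH); commercial (R)-(−)-linalool is taken as enantiopure.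

**Route**

Step 1
Reactants: 1 (R)-(−)-linalool [(3R)-3,7-dimethylocta-1,6-dien-3-ol]
Product: 2 (2E,6R)-2,6-dimethylocta-2,7-diene-1,6-diol
Conditions: SeO2 (0.2 equiv), t-BuOOH (2 equiv), salicylic acid (0.1 equiv), CH2Cl2, 25 °C
Reagents that add atoms: tert-butyl hydroperoxide, CC(C)(C)OO
Why: Riley allylic oxidation (ene reaction then [2,3]-sigmatropic shift) hydroxylates only the (E)-methyl group of the trisubstituted alkene and leaves the chiral-pool carbinol (future C16) untouched.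

Step 2
Reactants: 2 (2E,6R)-2,6-dimethylocta-2,7-diene-1,6-diol
Product: 3 (3R,6E)-8-bromo-3,7-dimethylocta-1,6-dien-3-ol
Conditions: CBr4 (1.1 equiv), PPh3 (1.15 equiv), CH2Cl2, −20 to 0 °C
Reagents that add atoms: carbon tetrabromide, BrC(Br)(Br)Br
Why: Appel reaction, in which the unhindered primary allylic alcohol forms the alkoxyphosphonium ion and is displaced by bromide (SN2) while the hindered tertiary alcohol does not react at low temperature.

Step 3
Reactants: 3 (3R,6E)-8-bromo-3,7-dimethylocta-1,6-dien-3-ol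
Product: 4 (3R,6E)-3,7-dimethyl-9-(4,4,5,5-tetramethyl-1,3,2-dioxaborolan-2-yl)nona-1,6-dien-3-ol
Conditions: CH2(Bpin)2 (1.3 equiv) premixed with NaOtBu (2.5 equiv), THF, 0 to 25 °C
Reagents that add atoms: bis[(pinacolato)boryl]methane, CC1(C)OB(CB2OC(C)(C)C(C)(C)O2)OC1(C)C
Why: deborylative alkylation, in which alkoxide-induced loss of one boryl group gives an α-boryl carbanion that displaces the primary allylic bromide (SN2) and adds C9 as CH2Bpin without touching the E-alkene.

Step 4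
Reactants: 4 (3R,6E)-3,7-dimethyl-9-(4,4,5,5-tetramethyl-1,3,2-dioxaborolan-2-yl)nona-1,6-dien-3-ol; 5 2-bromocyclopent-2-en-1-one
Product: 6 2-[(3E,7R)-7-hydroxy-3,7-dimethylnona-3,8-dien-1-yl]cyclopent-2-en-1-one
Conditions: Pd(OAc)2 (5 mol %), RuPhos (10 mol %), K3PO4 (3 equiv), toluene/H2O (10:1), 90 °C
Reagents that add atoms: none
Why: sp3–sp2 Suzuki–Miyaura coupling of the primary alkylboronate with the α-bromoenone forms the C8–C9 bond and leaves the electron-poor enone as a bromonium-inert mask of the future diene.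

Step 5
Reactants: 6 2-[(3E,7R)-7-hydroxy-3,7-dimethylnona-3,8-dien-1-yl]cyclopent-2-en-1-one
Product: 7 2-[(3E,7R)-7-{[dimethyl(prop-2-en-1-yl)silyl]oxy}-3,7-dimethylnona-3,8-dien-1-yl]cyclopent-2-en-1-one
Conditions: allyl(chloro)dimethylsilane (1.5 equiv), imidazole (2 equiv), DMAP (cat.), DMF, 40 °C
Reagents that add atoms: allyl(chloro)dimethylsilane, C=CC[Si](C)(C)Cl
Why: silylation of the tertiary alcohol (nucleophilic catalysis) blocks bromoetherification by the free hydroxyl and brings in the carbon atoms of the allylsilane.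

Step 6
Reactants: 7 2-[(3E,7R)-7-{[dimethyl(prop-2-en-1-yl)silyl]oxy}-3,7-dimethylnona-3,8-dien-1-yl]cyclopent-2-en-1-one
Product: 8 2-{(3E)-3-methyl-6-[(6R)-2,2,6-trimethyl-3,6-dihydro-2H-1,2-oxasilin-6-yl]hex-3-en-1-yl}cyclopent-2-en-1-one
Conditions: second-generation Grubbs catalyst (5 mol %), CH2Cl2 (0.005 M), 40 °C
Reagents that add atoms: none
Why: silicon-tethered ring-closing metathesis joins the two monosubstituted alkenes into a six-membered cyclic allylsiloxane (ethylene lost) faster than the trisubstituted alkene or the enone can react, which turns C18 into the γ-carbon of an allylsilane.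

Step 7
Reactants: 8 2-{(3E)-3-methyl-6-[(6R)-2,2,6-trimethyl-3,6-dihydro-2H-1,2-oxasilin-6-yl]hex-3-en-1-yl}cyclopent-2-en-1-one
Product: 10 2-{2-[(1S,2S,3R,6S)-6-bromo-2-ethenyl-3-hydroxy-1,3-dimethylcyclohexyl]ethyl}cyclopent-2-en-1-one, via bromodimethylsilyl ether 9 (not isolated)
Conditions: BDSB (Et2SBr·SbCl5Br, 1.1 equiv), MeNO2, −25 °C, 15 min; then K2CO3, THF/H2O, 25 °C
Reagents that add atoms: bromodiethylsulfonium bromopentachloroantimonate (BDSB), CC[S+](Br)CC.Cl[Sb-](Cl)(Cl)(Cl)(Cl)Br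
Why: Proposed new method: BDSB transfers Br+ to the electron-rich trisubstituted C11=C13 alkene and the tertiary cation at C11 is captured in a six-membered chair by C18, the γ-carbon of the tethered allylsiloxane (anti SE2′, silicon lost to bromide and then hydrolysed off), the closest known reactions being bromonium-initiated cation–olefin cyclizations and Hosomi–Sakurai terminations; the E-alkene places C11–Me axial and Br equatorial, and the siloxane ring holds O16 nearly eclipsed with C18=C19 so that O16 must be axial, which fixes C11, C13 and C18 relative to the linalool-derived C16.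

Step 8
Reactants: 10 2-{2-[(1S,2S,3R,6S)-6-bromo-2-ethenyl-3-hydroxy-1,3-dimethylcyclohexyl]ethyl}cyclopent-2-en-1-one
Product: 11 2-{2-[(1S,2S,3R,6S)-6-bromo-2-ethenyl-3-hydroxy-1,3-dimethylcyclohexyl]ethyl}-1-(propan-2-yl)cyclopent-2-en-1-ol (both carbinol epimers)
Conditions: iPrMgCl (3 equiv), CeCl3 (3 equiv), THF, −78 °C; then H2O
Reagents that add atoms: isopropylmagnesium chloride, CC(C)[Mg]Cl
Why: organocerium (Imamoto) 1,2-addition to the enone carbonyl gives the tertiary allylic alcohol that is the direct precursor of the 1-alkyl-2-isopropylcyclopentadiene, the new carbinol centre being destroyed in step 10 so that its configuration does not matter.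

Step 9
Reactants: 11 2-{2-[(1S,2S,3R,6S)-6-bromo-2-ethenyl-3-hydroxy-1,3-dimethylcyclohexyl]ethyl}-1-(propan-2-yl)cyclopent-2-en-1-ol
Product: 12 2-{2-[(1S,2S,3R,6S)-6-bromo-3-hydroxy-1,3-dimethyl-2-[(E)-2-(4,4,5,5-tetramethyl-1,3,2-dioxaborolan-2-yl)ethenyl]cyclohexyl]ethyl}-1-(propan-2-yl)cyclopent-2-en-1-ol
Conditions: vinylboronic acid pinacol ester (5 equiv), second-generation Hoveyda–Grubbs catalyst (10 mol %), CH2Cl2, 40 °C
Reagents that add atoms: 2-ethenyl-4,4,5,5-tetramethyl-1,3,2-dioxaborolane, C=CB1OC(C)(C)C(C)(C)O1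
Why: olefin cross-metathesis of the terminal vinyl group with the vinylboronate gives the E-alkenylboronate (thermodynamic E selectivity) while the trisubstituted ring alkene stays inert.

Step 10
Reactants: 12 2-{2-[(1S,2S,3R,6S)-6-bromo-3-hydroxy-1,3-dimethyl-2-[(E)-2-(4,4,5,5-tetramethyl-1,3,2-dioxaborolan-2-yl)ethenyl]cyclohexyl]ethyl}-1-(propan-2-yl)cyclopent-2-en-1-ol
Product: 14 norbornene boronate (Diels–Alder adduct; 4,5-didehydro-20-deoxy-20-endo-Bpin analogue of 16), via cyclopentadiene 13 (not isolated)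
Conditions: PPTS (5 mol %), toluene, 25 °C, 1 h; then iPr2NEt (10 mol %), BHT, toluene (0.005 M), 120 °C, 24 h
Reagents that add atoms: none
Why: intramolecular Diels–Alder reaction in which acid-induced dehydration of the tertiary allylic alcohol gives the 1,2-disubstituted cyclopentadiene 13, whose isomers interconvert by 1,5-hydrogen shifts so that the isomer tethered at a diene terminus adds the E-alkenylboronate through a chair-like six-membered tether (H18 eclipsing the alkene, diene anti to C16), forming ring B and the norbornene together and setting C8, C19 and C6, with Bpin endo at C20 because it is trans to C18, which the tether forces exo.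

Step 11
Reactants: 14 norbornene boronate (Diels–Alder adduct)
Product: 15 20-deoxy-20-(4,4,5,5-tetramethyl-1,3,2-dioxaborolan-2-yl) analogue of 16 (endo-isopropyl at C4; endo-Bpin at C20)
Conditions: H2 (1 atm), PtO2 (5 mol %), EtOAc, 25 °C
Reagents that add atoms: none
Why: heterogeneous catalytic hydrogenation adds H2 to the strained trisubstituted norbornene from the exo face (the endo face is blocked by the C19–C20 bridge and its endo boronate), which places the isopropyl group endo at C4.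

Step 12
Reactants: 15 20-deoxy-20-(4,4,5,5-tetramethyl-1,3,2-dioxaborolan-2-yl) analogue of 16
Product: 16 CNP0295684.1 (target)
Conditions: NaBO3·4H2O (5 equiv), THF/H2O (1:1), 25 °C
Reagents that add atoms: sodium perborate, [Na+].[O-]OB=O
Why: oxidation of the secondary alkylboronate with 1,2-migration of carbon from boron to oxygen proceeds with retention and gives the endo C20 alcohol without touching the secondary bromide.

**Compound list**

1 | (R)-(−)-linalool, (3R)-3,7-dimethylocta-1,6-dien-3-ol | CC(C)=CCC[C@@](C)(O)C=C | starting material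
2 | (2E,6R)-2,6-dimethylocta-2,7-diene-1,6-diol | OC/C(C)=C/CC[C@@](C)(O)C=C | intermediate
3 | (3R,6E)-8-bromo-3,7-dimethylocta-1,6-dien-3-ol | BrC/C(C)=C/CC[C@@](C)(O)C=C | intermediate
4 | (3R,6E)-3,7-dimethyl-9-(4,4,5,5-tetramethyl-1,3,2-dioxaborolan-2-yl)nona-1,6-dien-3-ol | CC1(C)OB(CC/C(C)=C/CC[C@@](C)(O)C=C)OC1(C)C | intermediate
5 | 2-bromocyclopent-2-en-1-one | O=C1CCC=C1Br | starting material
6 | 2-[(3E,7R)-7-hydroxy-3,7-dimethylnona-3,8-dien-1-yl]cyclopent-2-en-1-one | O=C1CCC=C1CC/C(C)=C/CC[C@@](C)(O)C=C | intermediate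
7 | 2-[(3E,7R)-7-{[dimethyl(prop-2-en-1-yl)silyl]oxy}-3,7-dimethylnona-3,8-dien-1-yl]cyclopent-2-en-1-one | O=C1CCC=C1CC/C(C)=C/CC[C@@](C)(O[Si](C)(C)CC=C)C=C | intermediate
8 | 2-{(3E)-3-methyl-6-[(6R)-2,2,6-trimethyl-3,6-dihydro-2H-1,2-oxasilin-6-yl]hex-3-en-1-yl}cyclopent-2-en-1-one | O=C1CCC=C1CC/C(C)=C/CC[C@@]2(C)O[Si](C)(C)CC=C2 | intermediate
9 | 2-{2-[(1S,2S,3R,6S)-6-bromo-3-{[bromo(dimethyl)silyl]oxy}-2-ethenyl-1,3-dimethylcyclohexyl]ethyl}cyclopent-2-en-1-one (bromodimethylsilyl ether of 10; not isolated) | O=C1CCC=C1CC[C@]2(C)[C@@H](Br)CC[C@@](C)(O[Si](C)(C)Br)[C@H]2C=C | intermediate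
10 | 2-{2-[(1S,2S,3R,6S)-6-bromo-2-ethenyl-3-hydroxy-1,3-dimethylcyclohexyl]ethyl}cyclopent-2-en-1-one | O=C1CCC=C1CC[C@]2(C)[C@@H](Br)CC[C@@](C)(O)[C@H]2C=C | intermediate
11 | 2-{2-[(1S,2S,3R,6S)-6-bromo-2-ethenyl-3-hydroxy-1,3-dimethylcyclohexyl]ethyl}-1-(propan-2-yl)cyclopent-2-en-1-ol (both carbinol epimers) | CC(C)C1(O)CCC=C1CC[C@]2(C)[C@@H](Br)CC[C@@](C)(O)[C@H]2C=C | intermediate
12 | 2-{2-[(1S,2S,3R,6S)-6-bromo-3-hydroxy-1,3-dimethyl-2-[(E)-2-(4,4,5,5-tetramethyl-1,3,2-dioxaborolan-2-yl)ethenyl]cyclohexyl]ethyl}-1-(propan-2-yl)cyclopent-2-en-1-ol | CC(C)C1(O)CCC=C1CC[C@]2(C)[C@@H](Br)CC[C@@](C)(O)[C@H]2/C=C/B3OC(C)(C)C(C)(C)O3 | intermediate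
13 | (1R,2S,3S,4S)-4-bromo-1,3-dimethyl-3-{2-[2-(propan-2-yl)cyclopenta-1,3-dien-1-yl]ethyl}-2-[(E)-2-(4,4,5,5-tetramethyl-1,3,2-dioxaborolan-2-yl)ethenyl]cyclohexan-1-ol (not isolated; in equilibrium with its 1,5-hydrogen-shift isomers) | CC(C)C1=C(CC[C@]2(C)[C@@H](Br)CC[C@@](C)(O)[C@H]2/C=C/B3OC(C)(C)C(C)(C)O3)CC=C1 | intermediate
14 | Diels–Alder adduct: 4,5-didehydro-20-deoxy-20-(pinacolboryl) analogue of 16 (C4=C5 norbornene; Bpin endo at C20) | CC(C)C1=C[C@H]2C[C@@]13CC[C@]1(C)[C@@H](Br)CC[C@@](C)(O)[C@H]1[C@@H]3[C@H]2B1OC(C)(C)C(C)(C)O1 | intermediate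
15 | 20-deoxy-20-(pinacolboryl) analogue of 16 (endo-isopropyl at C4; endo-Bpin at C20) | CC(C)[C@@H]1C[C@H]2C[C@@]13CC[C@]1(C)[C@@H](Br)CC[C@@](C)(O)[C@H]1[C@@H]3[C@H]2B1OC(C)(C)C(C)(C)O1 | intermediate
16 | CNP0295684.1: trans-decalin (equatorial Br at C13, axial tertiary OH at C16) fused at C8–C19 to a norbornane carrying endo-isopropyl at C4 and endo-OH at C20 | CC(C)[C@@H]1C[C@H]2C[C@@]13CC[C@]1(C)[C@@H](Br)CC[C@@](C)(O)[C@H]1[C@@H]3[C@H]2O | target

**Step count**
Total steps: 12. Longest linear sequence: 12 steps (1 to 16).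

**Steps most likely to fail**

Step 7 (bromonium cyclization). Br+ may attack the allylsiloxane instead of the C11=C13 alkene, or the silyl ether oxygen may capture the bromonium ion. The fallback installs bromine before any allylsilane exists. It sets out from 6: NBS in CH2Cl2 at 0 °C lets the free tertiary hydroxyl open the bromonium ion (6-endo bromoetherification). After separation from its diastereomer this gives the bromotetrahydropyran 2-{2-[(2R,3S,6R)-3-bromo-6-ethenyl-2,6-dimethyloxan-2-yl]ethyl}cyclopent-2-en-1-one F1. Cross-metathesis of its vinyl group with allyltrimethylsilane (second-generation Hoveyda–Grubbs catalyst) gives the allylsilane 2-{2-[(2R,3S,6R)-3-bromo-2,6-dimethyl-6-[(1E)-3-(trimethylsilyl)prop-1-en-1-yl]oxan-2-yl]ethyl}cyclopent-2-en-1-one F2. TiCl4 in CH2Cl2 at −78 °C then ionises the tertiary C11–O bond with bromine assistance, and the allylsilane closes ring A in an intramolecular Hosomi–Sakurai reaction to give 10, where the fallback comes back to the route.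

Step 10 (intramolecular Diels–Alder reaction). The alkenylboronate is only a modest dienophile, so diene dimerisation may compete; a regioisomer from the minor 5-isopropyl diene isomer, or the wrong facial approach, is also possible. The fallback uses a ketone-activated dienophile and unmasks the oxygen later by Baeyer–Villiger oxidation. It sets out from 11 and returns at 16:
- Cross-metathesis with methyl vinyl ketone gives the enone (3E)-4-[(1S,2S,3S,6R)-3-bromo-6-hydroxy-2-{2-[5-hydroxy-5-(propan-2-yl)cyclopent-1-en-1-yl]ethyl}-2,6-dimethylcyclohexyl]but-3-en-2-one F5.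
- PPTS, then 60 °C, generates the cyclopentadiene (3E)-4-[(1S,2S,3S,6R)-3-bromo-6-hydroxy-2,6-dimethyl-2-{2-[2-(propan-2-yl)cyclopenta-1,3-dien-1-yl]ethyl}cyclohexyl]but-3-en-2-one F6.
- F6 cyclises to the endo-acetyl norbornene (4,5-didehydro-20-deoxy-20-acetyl analogue of 16) F7; base is avoided so that the endo-acetyl group does not epimerise.
- Hydrogenation (H2, PtO2) gives the saturated methyl ketone (20-deoxy-20-acetyl analogue of 16) F8.
- Baeyer–Villiger oxidation (mCPBA, NaHCO3, CH2Cl2) gives, with retention, the C20 acetate of 16 F9.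
- K2CO3 in MeOH removes the acetyl group and gives 16.

Step 9 (cross-metathesis on a vinyl group flanked by two quaternary carbons). The fallback replaces metathesis by ozonolysis and olefination. It sets out from 10: O3 in CH2Cl2/MeOH at −78 °C, then Me2S, cleaves only the vinyl group (the enone alkene is electron-poor) and gives the aldehyde (1S,2S,3S,6R)-3-bromo-6-hydroxy-2,6-dimethyl-2-[2-(5-oxocyclopent-1-en-1-yl)ethyl]cyclohexane-1-carbaldehyde F3. Takai–Utimoto olefination (Cl2CHBpin, CrCl2, LiI, THF, 25 °C) gives the E-alkenylboronate 2-{2-[(1S,2S,3R,6S)-6-bromo-3-hydroxy-1,3-dimethyl-2-[(E)-2-(4,4,5,5-tetramethyl-1,3,2-dioxaborolan-2-yl)ethenyl]cyclohexyl]ethyl}cyclopent-2-en-1-one F4. iPrMgCl with CeCl3 at −78 °C then adds to the enone carbonyl faster than to the hindered pinacol boronate and gives 12, where the fallback comes back to the route.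

Further compounds
F1 | step 7 | 2-{2-[(2R,3S,6R)-3-bromo-6-ethenyl-2,6-dimethyloxan-2-yl]ethyl}cyclopent-2-en-1-one | O=C1CCC=C1CC[C@]2(C)[C@@H](Br)CC[C@](C)(C=C)O2
F2 | step 7 | 2-{2-[(2R,3S,6R)-3-bromo-2,6-dimethyl-6-[(1E)-3-(trimethylsilyl)prop-1-en-1-yl]oxan-2-yl]ethyl}cyclopent-2-en-1-one | O=C1CCC=C1CC[C@]2(C)[C@@H](Br)CC[C@](C)(/C=C/C[Si](C)(C)C)O2
F3 | step 9 | (1S,2S,3S,6R)-3-bromo-6-hydroxy-2,6-dimethyl-2-[2-(5-oxocyclopent-1-en-1-yl)ethyl]cyclohexane-1-carbaldehyde | O=C1CCC=C1CC[C@]2(C)[C@@H](Br)CC[C@@](C)(O)[C@H]2C=O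
F4 | step 9 | 2-{2-[(1S,2S,3R,6S)-6-bromo-3-hydroxy-1,3-dimethyl-2-[(E)-2-(4,4,5,5-tetramethyl-1,3,2-dioxaborolan-2-yl)ethenyl]cyclohexyl]ethyl}cyclopent-2-en-1-one | O=C1CCC=C1CC[C@]2(C)[C@@H](Br)CC[C@@](C)(O)[C@H]2/C=C/B3OC(C)(C)C(C)(C)O3
F5 | step 10 | (3E)-4-[(1S,2S,3S,6R)-3-bromo-6-hydroxy-2-{2-[5-hydroxy-5-(propan-2-yl)cyclopent-1-en-1-yl]ethyl}-2,6-dimethylcyclohexyl]but-3-en-2-one | CC(C)C1(O)CCC=C1CC[C@]2(C)[C@@H](Br)CC[C@@](C)(O)[C@H]2/C=C/C(C)=O
F6 | step 10 | (3E)-4-[(1S,2S,3S,6R)-3-bromo-6-hydroxy-2,6-dimethyl-2-{2-[2-(propan-2-yl)cyclopenta-1,3-dien-1-yl]ethyl}cyclohexyl]but-3-en-2-one | CC(C)C1=C(CC[C@]2(C)[C@@H](Br)CC[C@@](C)(O)[C@H]2/C=C/C(C)=O)CC=C1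
F7 | step 10 | 4,5-didehydro-20-deoxy-20-acetyl analogue of 16 (endo-acetyl norbornene) | CC(C)C1=C[C@H]2C[C@@]13CC[C@]1(C)[C@@H](Br)CC[C@@](C)(O)[C@H]1[C@@H]3[C@H]2C(C)=O
F8 | step 10 | 20-deoxy-20-acetyl analogue of 16 | CC(C)[C@@H]1C[C@H]2C[C@@]13CC[C@]1(C)[C@@H](Br)CC[C@@](C)(O)[C@H]1[C@@H]3[C@H]2C(C)=O
F9 | step 10 | C20 acetate of 16 | CC(C)[C@@H]1C[C@H]2C[C@@]13CC[C@]1(C)[C@@H](Br)CC[C@@](C)(O)[C@H]1[C@@H]3[C@H]2OC(C)=O
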